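## The problem

- The target 10 is an achiral, mirror-symmetric 1,2,3,5-tetrasubstituted benzene with no stereocentre. C1 carries the CH2C(O)NH2 arm, C4 the methoxy group, C3 and C5 iodine, C2 and C6 hydrogen.
- Its one structural demand is the contiguous array I–C3, MeO–C4, I–C5, an ether oxygen between two large halogens, placed para to a carbon chain.
- If the benzene ring is bought, this array can only come from iodination ortho to a free phenol and then alkylation of a hindered, weakly nucleophilic 2,6-diiodophenoxide. The order of events is then fixed and nothing is constructed.
- The functional groups limit the tools. The aryl C–I bonds do not tolerate organolithium or Grignard reagents, zerovalent palladium or nickel, hydrogenation or reducing radicals. The primary amide has acidic N–H bonds, and the benzylic CH2 is acidic.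
- The feature that allows a constructive plan is the ring segment C2(H)–C3(I)–C4(OMe)–C5(I)–C6(H). Atom for atom it is C2–C6 of a 3,5-diiodo-4-methoxypyrylium ring, whose sixth ring atom O1 stands where C1 of the target stands.
- The polarity of the parent 4-pyrone fits too: C3 and C5 are its only nucleophilic carbons (where iodine must go), and C2 and C6 its only electrophilic ones (where the new ring carbon must bond).
- The task thus becomes the exchange of O1 of a pyrylium ring for one carbon atom bearing the CH2CO2H arm, by attack at C2 and not C4, without loss of iodine.

## Retrosynthesis

**10 ⇒ 8 (amide C–N bond).** The primary amide is made last from 2-(3,5-diiodo-4-methoxyphenyl)acetic acid 8. The key step uses a basic ylide; a primary amide would bring acidic N–H bonds into it, and a 3-phosphoniopropanamide or ester would lose Ph3P by β-elimination. A carboxylate is the one form of the carboxyl group that survives ylide formation. The forward step is a routine activation and ammonolysis.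

**8 ⇒ 3 + 4 (ring bonds C1–C2 and C1–C6).** Both ring bonds to C1 are cut. C1 and its whole arm come from ylide 5, made from commercial (2-carboxyethyl)triphenylphosphonium bromide 4. C2–C6 with all four substituents come from 3,5-diiodo-4-methoxypyrylium triflate 3.
- Against cutting the C1–CH2 bond: a cross-coupling there would have to distinguish a third carbon–halogen bond from the two C–I bonds.
- Against cutting two ring bonds elsewhere: the mirror plane is lost and a regiochemical question arises (Alternative 2).
- Simplification: 3 has no carbon–carbon bond outside its ring and 4 is bought.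
- Forward demands: attack of the ylide at C2 (equivalent to C6), ring opening, and Wittig closure.

**3 ⇒ 2 (O–CH3 bond).** Methylation of the carbonyl oxygen of 3,5-diiodo-4H-pyran-4-one 2 serves three purposes:
- it turns the pyrone into a cation electrophilic enough for a phosphorus ylide;
- it fixes C4 as an enol ether, so the opened chain ends in a true aldehyde and not an unreactive enolate, as it would from neutral 2;
- it is the methyl ether of the target.

**2 ⇒ 1 (two C–I bonds).** Iodine is introduced on 4H-pyran-4-one 1, where C3 and C5 are the only nucleophilic carbons and symmetry excludes isomers. Iodination after arene formation would need two substitutions ortho to an anisole oxygen, which is sluggish.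

## Roads not taken

**Alternative 1: both C–I bonds and the O–CH3 bond cut (the obvious route).** Commercial 2-(4-hydroxyphenyl)acetamide A1 would be iodinated twice ortho to the hydroxyl group (I2/KI or ICl) to give 2-(4-hydroxy-3,5-diiodophenyl)acetamide A2, and A2 methylated (MeI, K2CO3) to 10.
- Step economy favours this road: two steps against four. It is the benchmark.
- It is set aside because it constructs nothing: every carbon, the oxygen and the side chain are bought in A1.
- The order is forced, since only the free phenol takes two iodines cleanly.
- The last step alkylates an electron-poor, doubly ortho-blocked phenoxide beside an amide N–H and an acidic benzylic CH2.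
- The chosen plan places each substituent by the innate polarity of a pyrone and attaches the C1 arm last, so salt 3 would serve any C1 substituent through the choice of ylide.

**Alternative 2: ring bonds C2–C3 and C1–C6 cut (pyran-2-one Diels–Alder).** 3,5-Diiodo-4-methoxy-2H-pyran-2-one A3 and but-3-ynamide A4 would undergo [4+2] cycloaddition and then lose carbon dioxide to give 10.
- A3 is unsymmetrical and no simpler than 3: its two iodines sit at electronically different carbons and its two oxygens must be differentiated.
- The weakly polarised terminal alkyne A4 can add in two orientations. The other one gives 2-(2,4-diiodo-3-methoxyphenyl)acetamide A5, and nothing in A3 clearly decides between them.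
- An unactivated alkyne needs high temperature, which endangers the C–I bonds and isomerises A4 to the allene.
- The chosen cut keeps the mirror plane, so no orientation question exists.

**Alternative 3: the C3–I and C4–O bonds cut (aryne difunctionalisation).** Fluoride would convert methyl 2-[3-iodo-4-(trimethylsilyl)-5-{[(trifluoromethyl)sulfonyl]oxy}phenyl]acetate A6 into the aryne methyl 2-(3,4-didehydro-5-iodophenyl)acetate A7, to be trapped by methoxide and an iodine electrophile.
- The iodine at C5 sits beside the C4 terminus of the triple bond. A nucleophile adds to the remote terminus C3, because the carbanion then forms at C4 next to the electron-withdrawing C–I bond and C4 is the hindered end.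
- Methoxide therefore ends at C3 and iodine at C4, giving methyl 2-(3,4-diiodo-5-methoxyphenyl)acetate A8, the wrong isomer.
- The target would need iodide as nucleophile and an "MeO+" electrophile, which does not exist as a practical reagent.
- A6 is a pentasubstituted benzene, harder to make than the target.

Key step: step 3

## Route

Step 1
Reactants: 1 4H-pyran-4-one
Product: 2 3,5-diiodo-4H-pyran-4-one
Conditions: NIS (2.4 equiv), CF3CO2H, 60 °C
Reagents that add atoms: N-iodosuccinimide, O=C1CCC(=O)N1I
Why: Electrophilic α-iodination of a vinylogous ester; C3 and C5 are the β-carbons of the two enol ether units and the only nucleophilic ring positions, and the symmetry of 1 leaves no regiochemical choice.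

Step 2
Reactants: 2 3,5-diiodo-4H-pyran-4-one
Product: 3 3,5-diiodo-4-methoxypyrylium trifluoromethanesulfonate
Conditions: MeOTf (1.5 equiv), ClCH2CH2Cl, 60 °C; precipitation with Et2O under N2
Reagents that add atoms: methyl trifluoromethanesulfonate, COS(=O)(=O)C(F)(F)F
Why: O-alkylation of the carbonyl oxygen of a 4-pyrone with a hard methylating agent, the standard entry to 4-methoxypyrylium salts; the product is an aromatic cation and the non-nucleophilic triflate cannot remove the methyl group again.

Step 3
Reactants: 3 3,5-diiodo-4-methoxypyrylium trifluoromethanesulfonate; 4 (2-carboxyethyl)triphenylphosphonium bromide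
Product: 8 2-(3,5-diiodo-4-methoxyphenyl)acetic acid, via ylide carboxylate 5 (not isolated), via pyranyl phosphonium betaine 6 (not isolated), via dienal ylide 7 (not isolated)
Conditions: 4 (1.1 equiv), NaN(SiMe3)2 (2.15 equiv), THF, −78 → 0 °C; added to 3 (1.0 equiv) in CH2Cl2, −78 °C; iPr2NEt (1.5 equiv), −78 → 50 °C; 1 M HCl
Reagents that add atoms: none
Why: Proposed new method: ylide 5 should add through carbon to C2 of the pyrylium ring of 3 (C2 and C6 are related by the mirror plane, so one α-adduct 6 results), the 2H-pyran 6 opens by thermal retro-6π-electrocyclisation of the O1–C2 bond to a 2,4-dienal, and iPr2NEt (or the internal carboxylate) removes the proton on the phosphonium carbon, now vinylogously acidified by the aldehyde, to give ylide 7. The carbocycle then closes by an intramolecular Wittig reaction of the ylide carbon on the aldehyde carbon (the former C6), a 6-exo-trig closure that can equally be read as a disrotatory 6π-electrocyclisation of the phosphonio-trienolate form of 7, and loss of Ph3PO makes the benzene ring and renders the sequence irreversible. The closest known reaction type is the conversion of 2,4,6-triarylpyrylium salts into benzenes by alkylidenetriphenylphosphoranes, together with the pyrylium-to-nitrobenzene exchange with nitromethane; to the best of present knowledge a 4-alkoxypyrylium salt with free α-positions and a carboxylate-bearing ylide have not been used in it. The selectivity needed is attack at C2 and not at C4, where loss of methoxide would give a 4-alkylidenepyran: C4 lies between two iodine atoms and is closed to a nucleophile as large as a triphenylphosphonium ylide, whereas C2 is an unhindered CH next to the oxonium centre. The (4E,6Z) geometry that closure requires is reached because 6 and its open form interconvert and the push-pull π-system of 7 has low rotational barriers. No stereocentre remains, since the two sp3 centres of 6 disappear on ring opening and aromatisation. The carboxylate form of the ylide blocks β-elimination of Ph3P, a phosphorus ylide does not attack C–I bonds at low temperature, and acid 8 is separated from Ph3PO by base extraction.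

Step 4
Reactants: 8 2-(3,5-diiodo-4-methoxyphenyl)acetic acid
Product: 10 2-(3,5-diiodo-4-methoxyphenyl)acetamide, via acyl imidazolide 9 (not isolated)
Conditions: CDI (1.2 equiv), THF, rt; then 28% aq NH3, 0 °C → rt
Reagents that add atoms: ammonia, N
Why: Amide formation through the acyl imidazolide 9; the neutral, room-temperature conditions leave the aryl C–I bonds and the methyl ether untouched, and ammonia is acylated faster than water.

## Compound list

1 | 4H-pyran-4-one | O=c1ccocc1 | starting material
2 | 3,5-diiodo-4H-pyran-4-one | O=c1c(I)cocc1I | intermediate
3 | 3,5-diiodo-4-methoxypyrylium trifluoromethanesulfonate | COc1c(I)c[o+]cc1I.[O-]S(=O)(=O)C(F)(F)F | intermediate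
4 | (2-carboxyethyl)triphenylphosphonium bromide | OC(=O)CC[P+](c1ccccc1)(c1ccccc1)c1ccccc1.[Br-] | starting material
5 | sodium 3-(triphenylphosphoranylidene)propanoate | [Na+].[O-]C(=O)CC=P(c1ccccc1)(c1ccccc1)c1ccccc1 | intermediate (not isolated)
6 | 3-(3,5-diiodo-4-methoxy-2H-pyran-2-yl)-3-(triphenylphosphonio)propanoate, inner salt (two transient sp3 centres, configuration unassigned, both lost in the same step) | [O-]C(=O)CC(C1OC=C(I)C(OC)=C1I)[P+](c1ccccc1)(c1ccccc1)c1ccccc1 | intermediate (not isolated)
7 | N,N-diisopropylethylammonium (4E,6Z)-5,7-diiodo-6-methoxy-8-oxo-3-(triphenylphosphoranylidene)octa-4,6-dienoate | CC[NH+](C(C)C)C(C)C.O=C/C(I)=C(OC)\C(I)=C/C(CC([O-])=O)=P(c1ccccc1)(c1ccccc1)c1ccccc1 | intermediate (not isolated)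
8 | 2-(3,5-diiodo-4-methoxyphenyl)acetic acid | COc1c(I)cc(CC(=O)O)cc1I | intermediate
9 | 1-[2-(3,5-diiodo-4-methoxyphenyl)acetyl]-1H-imidazole | COc1c(I)cc(CC(=O)n2ccnc2)cc1I | intermediate (not isolated)
10 | 2-(3,5-diiodo-4-methoxyphenyl)acetamide | COc1c(I)cc(CC(N)=O)cc1I | target

## Step count and risk

Total step count: 4. Longest linear sequence: 4 steps (1 → 2 → 3 → 8 → 10); 4 is purchased and enters at step 3.

**Step 3 (key step, proposed new method).**
- Most likely failures:
  - addition of the ylide at C4 with loss of methoxide in place of addition at C2;
  - transfer of the O-methyl group from the oxonium ion to carboxylate or bromide, returning the pyrone;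
  - intermolecular olefination of the opened aldehyde before it closes.
- All three arise because the cation offers several electrophilic sites and the chain-opened intermediate is bifunctional.
- Fallback (known chemistry only, sets out from 2, returns at 8). It uses the neutral pyrone, which has no leaving group at C4.
  - Base-mediated ring exchange of the 4-pyrone with nitromethane (KOtBu, tBuOH, heat) should give 2,6-diiodo-4-nitrophenol F1.
  - O-methylation (MeI, K2CO3, DMF) gives 1,3-diiodo-2-methoxy-5-nitrobenzene F2.
  - Reduction with iron powder and NH4Cl in aqueous ethanol gives 3,5-diiodo-4-methoxyaniline F3.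
  - Diazotisation (NaNO2, aqueous HCl, 0 °C) gives 3,5-diiodo-4-methoxybenzenediazonium chloride F4.
  - Meerwein arylation of 1,1-dichloroethene (CuCl2 cat., acetone–water) gives 1,3-diiodo-2-methoxy-5-(2,2,2-trichloroethyl)benzene F5.
  - Hydrolysis of the trichloromethyl group (H2SO4, AcOH, heat) gives 8.

**Step 1.**
- Most likely failure: incomplete second iodination, because the pyrone is partly O-protonated in the acid and the first iodine lowers the nucleophilicity of C5; acid-induced ring opening on prolonged heating is a second possibility.
- Fallback (sets out from 1, returns at 2): bromination by addition–elimination (Br2, CH2Cl2, then Et3N) to 3,5-dibromo-4H-pyran-4-one F6, then copper-catalysed halogen exchange (NaI, CuI cat., N,N'-dimethylethylenediamine, dioxane, 110 °C) to 2.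

**Step 2.**
- Most likely failure: slow O-methylation, because two α-iodine atoms lower the basicity of the carbonyl oxygen, and hydrolysis of the salt back to the pyrone on contact with moisture during isolation.
- Fallback (sets out from 2, returns at 3): the C4–O bond is formed instead of the O–CH3 bond. Tf2O (CH2Cl2, 0 °C) activates the carbonyl oxygen to give 3,5-diiodo-4-[(trifluoromethanesulfonyl)oxy]pyrylium trifluoromethanesulfonate F7. MeOSiMe3 then displaces the C4 triflate by addition–elimination to give 3, which is used without isolation.

## Further compounds

F1 | step 3 | 2,6-diiodo-4-nitrophenol | Oc1c(I)cc(cc1I)[N+](=O)[O-]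
F2 | step 3 | 1,3-diiodo-2-methoxy-5-nitrobenzene | COc1c(I)cc(cc1I)[N+](=O)[O-]
F3 | step 3 | 3,5-diiodo-4-methoxyaniline | COc1c(I)cc(N)cc1I
F4 | step 3 | 3,5-diiodo-4-methoxybenzenediazonium chloride | COc1c(I)cc(cc1I)[N+]#N.[Cl-]
F5 | step 3 | 1,3-diiodo-2-methoxy-5-(2,2,2-trichloroethyl)benzene | COc1c(I)cc(CC(Cl)(Cl)Cl)cc1I
F6 | step 1 | 3,5-dibromo-4H-pyran-4-one | O=c1c(Br)cocc1Br
F7 | step 2 | 3,5-diiodo-4-[(trifluoromethanesulfonyl)oxy]pyrylium trifluoromethanesulfonate | FC(F)(F)S(=O)(=O)Oc1c(I)c[o+]cc1I.[O-]S(=O)(=O)C(F)(F)F
A1 | alternative 1 | 2-(4-hydroxyphenyl)acetamide | NC(=O)Cc1ccc(O)cc1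
A2 | alternative 1 | 2-(4-hydroxy-3,5-diiodophenyl)acetamide | NC(=O)Cc1cc(I)c(O)c(I)c1
A3 | alternative 2 | 3,5-diiodo-4-methoxy-2H-pyran-2-one | COc1c(I)coc(=O)c1I
A4 | alternative 2 | but-3-ynamide | C#CCC(N)=O
A5 | alternative 2 | 2-(2,4-diiodo-3-methoxyphenyl)acetamide | COc1c(I)ccc(CC(N)=O)c1I
A6 | alternative 3 | methyl 2-[3-iodo-4-(trimethylsilyl)-5-{[(trifluoromethyl)sulfonyl]oxy}phenyl]acetate | COC(=O)Cc1cc(I)c([Si](C)(C)C)c(OS(=O)(=O)C(F)(F)F)c1
A7 | alternative 3 | methyl 2-(3,4-didehydro-5-iodophenyl)acetate (aryne) | COC(=O)CC1=CC#CC(I)=C1
A8 | alternative 3 | methyl 2-(3,4-diiodo-5-methoxyphenyl)acetate | COC(=O)Cc1cc(I)c(I)c(OC)c1
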